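Ring A of the 1‑arylnaphthalene (C4a, C5, C6, C7, C8, C8a) is disconnected at C4a–C5, C5–C6, C7–C8 and C8–C8a. This leads back to a benzene that already carries the C1 aryl group and both methyls, plus a two‑carbon ynol ether. The key step exploits the meta C5/C7 oxygen pair with C8–H. A photochemical Wolff shift turns a biaryl diazomethyl ketone into an arylketene that adds methoxyacetylene and electrocyclises, giving ring A as a C5 naphthol/C7 methyl ether in one operation. C6–H, then flanked by two methoxy groups, is hydroxylated by directed lithiation. The precursor is a 2‑aryl‑3,4‑dimethylphenyl diazomethyl ketone with the syringyl oxygen masked as an isopropyl ether.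

Key step: step 7

Remark: atom labels C1–C8a are those of the target naphthalene (aryl on C1, methyls on C2 and C3, ring A = C4a, C5–C8, C8a). Systematic names of intermediates carry their own locants, so the benzannulation product is a 5‑aryl‑naphthalen‑1‑ol. Methoxyacetylene is volatile and is assumed to be handled as a cold stock solution.

Step 1
Reactants: 1 4-bromo-2,6-dimethoxyphenol
Product: 2 5-bromo-1,3-dimethoxy-2-(propan-2-yloxy)benzene
Conditions: 2-bromopropane (excess), K2CO3, DMF, 70 °C
Reagents that add atoms: 2-bromopropane, CC(C)Br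
Why: Williamson ether synthesis, in which the phenoxide, although flanked by two methoxy groups, is alkylated by an excess of the secondary bromide in a dipolar aprotic solvent while the aryl bromide stays untouched.

Step 2
Reactants: 2 5-bromo-1,3-dimethoxy-2-(propan-2-yloxy)benzene
Product: 5 [3,5-dimethoxy-4-(propan-2-yloxy)phenyl]boronic acid, via aryllithium 3 (not isolated), via lithium aryltriisopropoxyborate 4 (not isolated)
Conditions: n-BuLi, THF, −78 °C; B(OiPr)3, −78 °C → rt; 1 M aq. HCl
Reagents that add atoms: triisopropyl borate, CC(C)OB(OC(C)C)OC(C)C; water, O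
Why: Bromine–lithium exchange at −78 °C outruns any ortho‑metalation, and borate trapping with acidic hydrolysis is the standard route to an arylboronic acid, here one without ortho substituents and therefore not prone to protodeboronation.

Step 3
Reactants: 6 2-amino-3,4-dimethylbenzoic acid
Product: 8 2-iodo-3,4-dimethylbenzoic acid, via arenediazonium chloride 7 (not isolated)
Conditions: NaNO2, aq. HCl, 0–5 °C; then KI, H2O, 0 → 70 °C
Reagents that add atoms: potassium iodide, [K+].[I-]
Why: Diazotisation followed by iodide displacement (Sandmeyer‑type iodination, which needs no copper) is the classical conversion of an anthranilic acid into a 2‑iodobenzoic acid and should tolerate the neighbouring methyl group.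

Step 4
Reactants: 8 2-iodo-3,4-dimethylbenzoic acid; 5 [3,5-dimethoxy-4-(propan-2-yloxy)phenyl]boronic acid
Product: 9 2-[3,5-dimethoxy-4-(propan-2-yloxy)phenyl]-3,4-dimethylbenzoic acid
Conditions: Pd(OAc)2 (3 mol %), SPhos (6 mol %), K3PO4 (4 equiv), 1,4-dioxane/H2O 4:1, 90 °C; then aq. HCl to pH 2
Reagents that add atoms: none
Why: Suzuki–Miyaura coupling, in which the bulky electron‑rich phosphine drives oxidative addition and reductive elimination at the doubly ortho‑substituted iodide, the boronic acid has no ortho substituent so only a di‑ortho‑substituted biaryl forms, and 2‑halobenzoic acids are known to couple as carboxylates when extra base is present.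

Step 5
Reactants: 9 2-[3,5-dimethoxy-4-(propan-2-yloxy)phenyl]-3,4-dimethylbenzoic acid
Product: 11 2-diazo-1-{2-[3,5-dimethoxy-4-(propan-2-yloxy)phenyl]-3,4-dimethylphenyl}ethan-1-one, via acid chloride 10 (not isolated)
Conditions: (COCl)2, cat. DMF, CH2Cl2, 0 °C → rt; evaporate; CH2N2 (3 equiv), Et2O, 0 °C
Reagents that add atoms: diazomethane, C=[N+]=[N-]
Why: Acylation of diazomethane by an acid chloride (first stage of the Arndt–Eistert sequence), where the chloride is made without Lewis acid so the electron‑rich neighbouring ring is not acylated and excess diazomethane removes HCl as chloromethane so the diazoketone survives.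

Step 6
Reactants: 12 chloroacetaldehyde dimethyl acetal (2-chloro-1,1-dimethoxyethane)
Product: 14 methoxyacetylene (methoxyethyne), via sodium methoxyacetylide 13 (not isolated)
Conditions: NaNH2 (3 equiv), liquid NH3, −33 °C; then cold saturated aq. NaCl, −70 °C → rt, distilled into a −78 °C trap and kept as a solution in ClCH2CH2Cl at −20 °C
Reagents that add atoms: none
Why: Twofold amide‑induced elimination (methanol, then HCl) gives the acetylide salt, which is protonated on aqueous quench, the established laboratory preparation of the lower alkoxyacetylenes.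

Step 7
Reactants: 11 2-diazo-1-{2-[3,5-dimethoxy-4-(propan-2-yloxy)phenyl]-3,4-dimethylphenyl}ethan-1-one; 14 methoxyacetylene
Product: 18 5-[3,5-dimethoxy-4-(propan-2-yloxy)phenyl]-3-methoxy-6,7-dimethylnaphthalen-1-ol, via arylketene 15 (not isolated), via 4-aryl-3-methoxycyclobutenone 16 (not isolated), via dienylketene 17 (not isolated)
Conditions: 14 (4 equiv), degassed ClCH2CH2Cl, hν (254 nm, low-pressure Hg lamps, sealed quartz tube), 20 °C; then 80 °C, sealed tube
Reagents that add atoms: none
Why: Light expels N2 from 11 with 1,2‑shift of the aryl group (photo‑Wolff rearrangement, C8–C8a) to give arylketene 15, whose central carbon is attacked by the nucleophilic terminal carbon of the ynol ether in a [2+2] cycloaddition (C5–C6 and C7–C8), giving cyclobutenone 16 with the methoxy carbon bonded to the former ketene CH. Reversible 4π electrocyclic opening of 16 gives dienylketene 17, and ring A closes by 6π electrocyclisation of the ketene carbon onto the benzene carbon ortho to the side chain (C4a–C5), followed by tautomerisation of the cyclohexadienone to the naphthol. The closest known reaction type is the Danheiser photochemical benzannulation of aryl diazomethyl ketones with alkoxy‑ or siloxyalkynes to 3‑oxygenated 1‑naphthols. No stereocentre remains in the product, since the C4 centre of 16 is transient and racemic. Two selectivities are needed: the orientation of the [2+2], fixed by the polarisation of methoxyacetylene so that OMe ends on C7 beside C8–H and the hydroxyl on C5, and the site of closure, fixed because the other ortho carbon of the benzene carries the aryl group and only C4a is free. Excess alkyne at room temperature should outrun closure of ketene 15 onto the pendant aryl ring, which would require dearomatising both rings.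

Step 8
Reactants: 18 5-[3,5-dimethoxy-4-(propan-2-yloxy)phenyl]-3-methoxy-6,7-dimethylnaphthalen-1-ol
Product: 19 1-[3,5-dimethoxy-4-(propan-2-yloxy)phenyl]-5,7-dimethoxy-2,3-dimethylnaphthalene
Conditions: MeI, K2CO3, acetone, reflux
Reagents that add atoms: iodomethane, CI
Why: Williamson methylation of an unhindered naphthol (C5–OH, peri only to C4–H) is reliable and leaves all other groups untouched.

Step 9
Reactants: 19 1-[3,5-dimethoxy-4-(propan-2-yloxy)phenyl]-5,7-dimethoxy-2,3-dimethylnaphthalene
Product: 22 5-[3,5-dimethoxy-4-(propan-2-yloxy)phenyl]-1,3-dimethoxy-6,7-dimethylnaphthalen-2-ol, via C6 aryllithium 20 (not isolated), via dimethyl arylboronate 21 (not isolated)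
Conditions: n-BuLi (1.2 equiv), THF, 0 °C → rt; B(OMe)3, −78 °C → rt; AcOH, then 30% aq. H2O2, 0 °C → rt
Reagents that add atoms: hydrogen peroxide, OO
Why: Directed ortho‑metalation, in which C6–H between two methoxy groups is the most acidic ring proton (cooperative coordination and inductive effects), the alkyl aryl ethers are inert to n‑BuLi, and borylation followed by peroxide oxidation (boron‑to‑oxygen 1,2‑aryl shift) converts the C–Li bond into the phenol.

Step 10
Reactants: 22 5-[3,5-dimethoxy-4-(propan-2-yloxy)phenyl]-1,3-dimethoxy-6,7-dimethylnaphthalen-2-ol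
Product: 23 sacidumlignan A, 5-(4-hydroxy-3,5-dimethoxyphenyl)-1,3-dimethoxy-6,7-dimethylnaphthalen-2-ol
Conditions: BCl3 (3 equiv), CH2Cl2, −78 → 0 °C; then MeOH, H2O
Reagents that add atoms: none
Why: Lewis‑acid ether cleavage, in which BCl3 complexes the crowded isopropyl ether oxygen and chloride breaks the secondary alkyl–oxygen bond much faster than any methyl–oxygen bond at or below 0 °C, a well‑established selective deisopropylation.

Compound list
1 | 4-bromo-2,6-dimethoxyphenol | COc1cc(Br)cc(OC)c1O | starting material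
2 | 5-bromo-1,3-dimethoxy-2-(propan-2-yloxy)benzene | COc1cc(Br)cc(OC)c1OC(C)C | intermediate
3 | [3,5-dimethoxy-4-(propan-2-yloxy)phenyl]lithium | [Li]c1cc(OC)c(OC(C)C)c(OC)c1 | intermediate (not isolated)
4 | lithium [3,5-dimethoxy-4-(propan-2-yloxy)phenyl]tri(propan-2-yloxy)borate | [Li+].CC(C)O[B-](OC(C)C)(OC(C)C)c1cc(OC)c(OC(C)C)c(OC)c1 | intermediate (not isolated)
5 | [3,5-dimethoxy-4-(propan-2-yloxy)phenyl]boronic acid | COc1cc(B(O)O)cc(OC)c1OC(C)C | intermediate
6 | 2-amino-3,4-dimethylbenzoic acid | Cc1ccc(C(=O)O)c(N)c1C | starting material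
7 | 6-carboxy-2,3-dimethylbenzenediazonium chloride | Cc1ccc(C(=O)O)c([N+]#N)c1C.[Cl-] | intermediate (not isolated)
8 | 2-iodo-3,4-dimethylbenzoic acid | Cc1ccc(C(=O)O)c(I)c1C | intermediate
9 | 2-[3,5-dimethoxy-4-(propan-2-yloxy)phenyl]-3,4-dimethylbenzoic acid | Cc1ccc(C(=O)O)c(-c2cc(OC)c(OC(C)C)c(OC)c2)c1C | intermediate
10 | 2-[3,5-dimethoxy-4-(propan-2-yloxy)phenyl]-3,4-dimethylbenzoyl chloride | Cc1ccc(C(Cl)=O)c(-c2cc(OC)c(OC(C)C)c(OC)c2)c1C | intermediate (not isolated)
11 | 2-diazo-1-{2-[3,5-dimethoxy-4-(propan-2-yloxy)phenyl]-3,4-dimethylphenyl}ethan-1-one | Cc1ccc(C(=O)C=[N+]=[N-])c(-c2cc(OC)c(OC(C)C)c(OC)c2)c1C | intermediate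
12 | chloroacetaldehyde dimethyl acetal (2-chloro-1,1-dimethoxyethane) | COC(CCl)OC | starting material
13 | sodium methoxyacetylide | [Na+].[C-]#COC | intermediate (not isolated)
14 | methoxyacetylene (methoxyethyne) | COC#C | intermediate
15 | 2-{2-[3,5-dimethoxy-4-(propan-2-yloxy)phenyl]-3,4-dimethylphenyl}ethen-1-one (arylketene) | Cc1ccc(C=C=O)c(-c2cc(OC)c(OC(C)C)c(OC)c2)c1C | intermediate (not isolated)
16 | 4-{2-[3,5-dimethoxy-4-(propan-2-yloxy)phenyl]-3,4-dimethylphenyl}-3-methoxycyclobut-2-en-1-one (racemic at C4) | COC1=CC(=O)C1c1ccc(C)c(C)c1-c1cc(OC)c(OC(C)C)c(OC)c1 | intermediate (not isolated)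
17 | (3E)-4-{2-[3,5-dimethoxy-4-(propan-2-yloxy)phenyl]-3,4-dimethylphenyl}-3-methoxybuta-1,3-dien-1-one (dienylketene, aryl cis to the ketenyl group) | O=C=C/C(OC)=C\c1ccc(C)c(C)c1-c1cc(OC)c(OC(C)C)c(OC)c1 | intermediate (not isolated)
18 | 5-[3,5-dimethoxy-4-(propan-2-yloxy)phenyl]-3-methoxy-6,7-dimethylnaphthalen-1-ol | COc1cc(-c2c(C)c(C)cc3c(O)cc(OC)cc23)cc(OC)c1OC(C)C | intermediate
19 | 1-[3,5-dimethoxy-4-(propan-2-yloxy)phenyl]-5,7-dimethoxy-2,3-dimethylnaphthalene | COc1cc(-c2c(C)c(C)cc3c(OC)cc(OC)cc23)cc(OC)c1OC(C)C | intermediate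
20 | {5-[3,5-dimethoxy-4-(propan-2-yloxy)phenyl]-1,3-dimethoxy-6,7-dimethylnaphthalen-2-yl}lithium | [Li]c1c(OC)cc2c(-c3cc(OC)c(OC(C)C)c(OC)c3)c(C)c(C)cc2c1OC | intermediate (not isolated)
21 | dimethyl {5-[3,5-dimethoxy-4-(propan-2-yloxy)phenyl]-1,3-dimethoxy-6,7-dimethylnaphthalen-2-yl}boronate | COB(OC)c1c(OC)cc2c(-c3cc(OC)c(OC(C)C)c(OC)c3)c(C)c(C)cc2c1OC | intermediate (not isolated)
22 | 5-[3,5-dimethoxy-4-(propan-2-yloxy)phenyl]-1,3-dimethoxy-6,7-dimethylnaphthalen-2-ol | COc1cc(-c2c(C)c(C)cc3c(OC)c(O)c(OC)cc23)cc(OC)c1OC(C)C | intermediate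
23 | sacidumlignan A, 5-(4-hydroxy-3,5-dimethoxyphenyl)-1,3-dimethoxy-6,7-dimethylnaphthalen-2-ol | COc1cc(-c2c(C)c(C)cc3c(OC)c(O)c(OC)cc23)cc(OC)c1O | target

Total step count: 10. Longest linear sequence: 8 steps (steps 1, 2, 4, 5, 7, 8, 9, 10, from 4-bromo-2,6-dimethoxyphenol).

Steps most likely to fail

Step 7. Capture of the short‑lived ketene by a volatile alkyne may lose out to attack of the excited diazoketone or carbene on the neighbouring trialkoxyphenyl ring, or to secondary photoreactions. The thermal electrocyclic stage may stall at the cyclobutenone, and the naphthol formed may be acylated by unreacted ketene; brief K2CO3/MeOH treatment of the crude product would reverse the acylation. If light‑driven ketene generation is the problem, the ketene would be made in the dark. The fallback sets out from 11: silver‑catalysed Wolff rearrangement in water (PhCO2Ag, Et3N, THF/H2O, Arndt–Eistert homologation) should give {2-[3,5-dimethoxy-4-(propan-2-yloxy)phenyl]-3,4-dimethylphenyl}acetic acid F1. Oxalyl chloride with catalytic DMF should convert it into {2-[3,5-dimethoxy-4-(propan-2-yloxy)phenyl]-3,4-dimethylphenyl}acetyl chloride F2. Slow addition of Et3N to F2 and excess 14 in Et2O at 0 °C should generate arylketene 15 by dehydrochlorination and trap it as cyclobutenone 16. Heating 16 in toluene at 80–110 °C should then give naphthol 18, where the route resumes.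

Step 9. Metalation may occur at a competing site (C8, C4 or the pendant ring), the doubly ortho‑substituted boronate may protodeboronate before oxidation, or the electron‑rich naphthol may be over‑oxidised by peroxide. The fallback sets out from 18 and introduces the C6 oxygen without organolithium chemistry. Magnesium‑mediated ortho‑formylation (MgCl2, Et3N, paraformaldehyde, MeCN, reflux) at C6, the only free position ortho to the C5 hydroxyl, should give 5-[3,5-dimethoxy-4-(propan-2-yloxy)phenyl]-1-hydroxy-3-methoxy-6,7-dimethylnaphthalene-2-carbaldehyde F3. Methylation (MeI, K2CO3, DMF) should give 5-[3,5-dimethoxy-4-(propan-2-yloxy)phenyl]-1,3-dimethoxy-6,7-dimethylnaphthalene-2-carbaldehyde F4. Baeyer–Villiger (Dakin‑type) oxidation with mCPBA in CH2Cl2 at 0 °C should give 5-[3,5-dimethoxy-4-(propan-2-yloxy)phenyl]-1,3-dimethoxy-6,7-dimethylnaphthalen-2-yl formate F5. Methanolysis (K2CO3, MeOH) should deliver phenol 22, where the route resumes.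

Step 4. Transmetalation may be slow and reductive loss of iodine may compete at an aryl iodide flanked by a methyl group and a palladium‑binding carboxylate. The fallback sets out from 8 and moves the coupling to the neutral ester. Esterification (MeI, K2CO3, DMF) should give methyl 2-iodo-3,4-dimethylbenzoate F6. Suzuki–Miyaura coupling with 5 (Pd(OAc)2, SPhos, K3PO4, toluene/H2O, 90 °C) should give methyl 2-[3,5-dimethoxy-4-(propan-2-yloxy)phenyl]-3,4-dimethylbenzoate F7. Saponification (NaOH, MeOH/H2O, 60 °C, then aq. HCl) should return acid 9, where the route resumes.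

Further compounds
F1 | step 7 | {2-[3,5-dimethoxy-4-(propan-2-yloxy)phenyl]-3,4-dimethylphenyl}acetic acid | Cc1ccc(CC(=O)O)c(-c2cc(OC)c(OC(C)C)c(OC)c2)c1C
F2 | step 7 | {2-[3,5-dimethoxy-4-(propan-2-yloxy)phenyl]-3,4-dimethylphenyl}acetyl chloride | Cc1ccc(CC(Cl)=O)c(-c2cc(OC)c(OC(C)C)c(OC)c2)c1C
F3 | step 9 | 5-[3,5-dimethoxy-4-(propan-2-yloxy)phenyl]-1-hydroxy-3-methoxy-6,7-dimethylnaphthalene-2-carbaldehyde | COc1cc(-c2c(C)c(C)cc3c(O)c(C=O)c(OC)cc23)cc(OC)c1OC(C)C
F4 | step 9 | 5-[3,5-dimethoxy-4-(propan-2-yloxy)phenyl]-1,3-dimethoxy-6,7-dimethylnaphthalene-2-carbaldehyde | COc1cc(-c2c(C)c(C)cc3c(OC)c(C=O)c(OC)cc23)cc(OC)c1OC(C)C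
F5 | step 9 | 5-[3,5-dimethoxy-4-(propan-2-yloxy)phenyl]-1,3-dimethoxy-6,7-dimethylnaphthalen-2-yl formate | COc1cc(-c2c(C)c(C)cc3c(OC)c(OC=O)c(OC)cc23)cc(OC)c1OC(C)C
F6 | step 4 | methyl 2-iodo-3,4-dimethylbenzoate | Cc1ccc(C(=O)OC)c(I)c1C
F7 | step 4 | methyl 2-[3,5-dimethoxy-4-(propan-2-yloxy)phenyl]-3,4-dimethylbenzoate | Cc1ccc(C(=O)OC)c(-c2cc(OC)c(OC(C)C)c(OC)c2)c1C
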